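In a closed flask every percent of substrate charged stays in some form, so a falling sum of target and other capture product means material is passing on to something unread.

all flasks: substrate 0.050 M
- dusk: first nucleophile 1.3 equiv; second nucleophile 3 equiv; the very flask that is asked about, followed so far
- flask: first nucleophile 1.30 equiv; second nucleophile 3.00 equiv; time 6.0 d

dusk run (percent of the substrate charged)

| time / h | target / % | other capture product / % |
|---|---|---|
| 10.0 | 36.3 | 29.3 |
| 20.0 | 35.6 | 36.9 |
| 30.0 | 28.4 | 39.0 |
| 40.0 | 22.4 | 38.6 |

(readings scatter by 0.5 percentage points)

- ratio of target to other capture product at 40 min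
- ratio of target to other capture product at 6.0 d
- which of target and other capture product there is more of at 6.0 d



The dusk run is this flask, followed to 40.0 h. From 20.0 h to 40.0 h that sum falls by 12 percentage points, and target falls by 13 points, so the loss reads as target's. Over the last interval the other capture product drops 0.4 points, less than the scatter, so it is taken as flat.

Two times remain. One is the half-life of target, the time in which target halves in its falling stretch, read as 29.9 h. The other is the asked 6.0 d, longer than that half-life: it spans 4.81 of them. Carried on from its last reading at that half-life, target is reckoned at 2.01 % at the asked time. Against a flat 38.6 %, this reckoning gives a ratio of 0.0522.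

The forecast gives 1.6 at 40 min and 0.15 at 6.0 d, with range 0.05 to 0.4, and other capture product ahead. It differs from this reckoning: it puts the other capture product at 12 to 16 percent, “as it decays more slowly”.

The flask gives 1.62 at 40 min and 0.0411 at 6.0 d, with other capture product ahead: 39.1 % against 1.61 % target, where 2.01 % was reckoned.

    first nucleophile + intermediate → target (k = 0.0295 M⁻¹ s⁻¹)
    intermediate → decomposed reagent (k = 1.31 × 10⁻⁶ s⁻¹)
    intermediate → solvolysis product (k = 1.92 × 10⁻⁴ s⁻¹)
    second nucleophile + intermediate → other capture product (k = 0.00770 M⁻¹ s⁻¹)
    target → over-reaction product (k = 7.13 × 10⁻⁶ s⁻¹)
    substrate → intermediate (k = 4.11 × 10⁻⁵ s⁻¹)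

The other capture product stands at 39.1 % after 3.00 d and 39.1 % after 6.00 d. The neighbour flask with 3.20 equiv of first nucleophile is given the same half-life, counted roughly from the start over the same 6.0 d: 3.56 % of the target made is reckoned to remain. That neighbour made 76.0 % target, counting its over-reaction product, so 2.70 % is reckoned. That neighbour holds 2.28 % target at 6.00 d.

The earlier runs and the new flask stem from a simulated flask from invented constants.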